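## The problem

Compound 18 is a flavone with no stereocentre, so the synthesis is a matter of regiochemistry and protecting-group economy, not of configuration. Ring A is fully substituted: C5, C7 and C8 carry methoxy groups, C6 a free hydroxyl and C8a the ring oxygen, so five contiguous oxygens must be placed and three kinds told apart. Ring B is joined to C2 through a carbon flanked by a hydroxyl (C2') and a methoxy group (C6'), and C4a on ring A is flanked likewise. Any union that needs an enolate or a metal at these positions therefore works against two ortho substituents on each side. A free 1,3-diketone between two rings that both carried a free ortho hydroxyl could close in either direction, so the sense of pyranone formation has to be imposed. The 5-methoxy group peri to the C4 carbonyl is the first ether to fall to boron or aluminium halides, a ring A with both C6 and C8a oxygens free is a hydroquinone that oxidizes to the quinone, and the C2=C3 bond can be over-reduced, so the end game must be neutral and mild. The enabling feature is the C4–C3–C2 unit: a three-carbon chain oxygenated at both ends between two aryl groups is the pattern of a 3,5-diarylisoxazole. The C4a carbon that would carry the nitrile oxide sits between two oxygenated carbons (C5 and C8a) that shield such a dipole.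

## Retrosynthesis

**18 to 17.** The two free hydroxyls of 18 (C6–OH, C2'–OH) are traced to benzyl ethers in 17, cutting two O–CH2Ph bonds. Benzyl is preferred to further methyl ethers because no demethylating agent would spare the more labile 5-methoxy group, whereas hydrogenolysis is neutral. Compound 17 is no simpler in skeleton, but it has no free phenol, which the earlier chemistry requires. The forward step must remove both benzyl groups without saturating C2=C3.

**17 to 16 to 15.** In 17 the O1–C2 bond is cut and the C4 carbonyl is traced to a nitrogen-bearing carbon, giving enaminone 16 with the C8a oxygen held as a MOM acetal. Compound 16 is the product of N–O scission of isoxazole 15. The neighbouring cut, a free 1,3-diketone made by acyl transfer to an acetophenone enolate, would need enolate formation next to a hexasubstituted ring and a 2,6-disubstituted benzoyl partner. The isoxazole carries the same oxidation pattern without any enolate, as a robust aromatic ring. The forward steps must cleave N–O without touching the benzyl ethers, then unmask only the C8a oxygen, so that closure onto C2 is the only six-membered option.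

**15 to 11 and 14 (key cut).** Isoxazole 15 is cut at C4–C3 and O–C2 (flavone numbering), the two bonds made by a nitrile oxide–alkyne cycloaddition. This gives ring A nitrile oxide 11 and ring B alkyne 14.
- Against the reverse pairing: a ring B nitrile oxide would require chlorinating an oxime whose electron-rich ring still has three free positions, whereas ring A has none.
- Against a C2–C1' cross-coupling: that would join a di-ortho-substituted arylmetal to a 2-halochromone at the most hindered bond.
- Simplification: the precursors are two monocyclic arenes of similar size, each close to a commercial benzaldehyde.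
- Forward demand: 3,5-regioselectivity, and cycloaddition faster than dimerization of the dipole.

**11 to 9 to 8.** The nitrile oxide is traced through aldoxime 9 to aldehyde 8, the C=N–O unit going back to the formyl carbon that becomes C4. This is the standard entry to nitrile oxides and needs only condensation and a formal dehydrogenation. The MOM acetal must survive the chlorination and the base.

**8 to 7 to 6.** Removing the MOM group gives salicylaldehyde 7, and cutting the C4a–CHO bond gives phenol 6. The formyl carbon cannot be carried from the starting material, because the original aldehyde carbon sits where the C8a oxygen is needed. Phenol 6 has a single ring hydrogen, ortho to the hydroxyl, so ortho-formylation has no regiochemical choice to make.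

**6 to 4 to 3 to 2 to 1.** The C8a oxygen of 6 is traced to the formyl group of aldehyde 4 (aryl migration to oxygen). The C8 methoxy group of 4 is traced to the bromine of 3, the bromine to a ring hydrogen of 2, and the benzyl ether of 2 to the phenol of syringaldehyde 1. The OMe/OH/OMe triad of 1 maps onto C5/C6/C7 with the C6 oxygen already differentiated. Because 1 is symmetric, bromination at either free position gives the same product. The forward sequence needs one copper-mediated C–O coupling next to an aldehyde.

**14 to 13 to 12.** The terminal alkyne carbon of 14 is cut off, leaving aldehyde 13 (one-carbon homologation), and the benzyl group is removed to give commercial 2-hydroxy-6-methoxybenzaldehyde 12. Compound 12 already holds the OH/OMe distinction of ring B, which an aryl halide route to the alkyne would have to create.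

## Roads not taken

**Alternative 1:** Ring A is cut at C4a–C8a and traced to a four-membered ring.
- Forward key step: dimethyl squarate A3 would take up an α-lithiated enol ether at one carbonyl and, after silylation of the tertiary alkoxide, give 4-[(tert-butyldimethylsilyl)oxy]-2,3-dimethoxy-4-(1-methoxyethenyl)cyclobut-2-en-1-one A2. Heating A2 should open the ring to a dienylketene, and 6π closure and tautomerization would then give 4-[(tert-butyldimethylsilyl)oxy]-2,3,5-trimethoxyphenol A1.
- Merits: every oxygen is placed by construction, with no halogenation, copper coupling or Baeyer–Villiger step, and the C6 oxygen arrives as a silyl ether.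
- Weak points: A1 is only the silyl analogue of phenol 6, so the pyranone, the hindered union with ring B and the C4 carbon are all still to come. A2 needs cryogenic organolithium chemistry and silylation of a hindered tertiary alcohol. The silyl ether on a hydroquinone oxygen between two methoxy groups is less likely than benzyl to survive the later base and acid.
- Comparison: it reaches the ring A phenol in about three steps from A3 against four from 1, and with cleaner regiochemical logic. The chosen plan sets against this a commodity starting material whose symmetry makes the bromination unambiguous, and a protecting group that lasts to the end. Alternative 1 is also a ring A synthesis, not a flavone strategy, and would still need a fragment union such as the one chosen.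

**Alternative 2:** Ring B is cut at C1'–C2' and C5'–C6' and grown on a finished chromone.
- Forward key step: cyclobut-2-en-1-one A6 and 6-(benzyloxy)-5,7,8-trimethoxy-2-(methoxyethynyl)-4H-chromen-4-one A5 would be heated together. A6 opens to a vinylketene, which adds [2+2] to the ynol ether of A5; 4π opening, 6π closure and tautomerization would then give 6-(benzyloxy)-2-(2-hydroxy-6-methoxyphenyl)-5,7,8-trimethoxy-4H-chromen-4-one A4.
- Merits: the 2'-OH and 6'-OMe emerge differentiated with no protecting group on ring B, the hindered C2–C1' bond is never formed by coupling, and A4 is one hydrogenolysis from 18.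
- Weak points: the ynol ether of A5 is conjugated with the chromone carbonyl, a push–pull alkyne whose reduced nucleophilicity works against the ketene [2+2] step. A5 itself requires the complete ring A chromone plus a labile alkoxyethynyl unit at C2. A6 is volatile and prone to polymerize. The ring built de novo is the one available commercially as 12.
- Comparison: the end game is two steps shorter than the chosen one, which the isoxazole route cannot match. Against that, both partners of the chosen key step come from routine aldehyde chemistry, and its reaction type is established for hindered aryl partners.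

**Alternative 3:** The pyranone is cut at C4a–C4, C4–C3 and O1–C2 in a three-component union.
- Forward key step: 4-(benzyloxy)-2-iodo-3,5,6-trimethoxyphenol A8, which is one iodination away from phenol 6, would be combined with carbon monoxide A9 and alkyne 14 under PdCl2(PPh3)2 catalysis in diethylamine. This should give 6-(benzyloxy)-2-[2-(benzyloxy)-6-methoxyphenyl]-5,7,8-trimethoxy-4H-chromen-4-one A7. A7 is the same compound as 17, so only the final hydrogenolysis would remain.
- Merits: three bonds form in one operation and the route reuses 6 and 14. It would reach 18 in about nine steps overall against fourteen, with no formylation, oxime, N–O cleavage or acid cyclization. In step economy it is clearly the better road.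
- Weak points: oxidative addition of zerovalent palladium must occur at a C–I bond flanked by OH and OMe on a pentaoxygenated ring. A8 is an iodinated hydroquinone monoether, liable to oxidation and to loss of iodine. Direct alkynylation without uptake of A9, followed by five-membered ring closure, competes with the carbonylative path. The intermediate ynone can also close 5-exo as well as 6-endo, so A7 is not the only possible outcome.
- Comparison: the chosen plan pays five extra steps. In return no step depends on a catalytic cycle at the hexasubstituted ring, C4 is installed by a formylation that has no alternative site, and the isoxazole fixes the regiochemistry of heterocycle formation.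

Key step: step 11

Assumption: nitrile oxide 11, flanked by OMe and OMOM, is taken to be persistent enough to be worked up and carried into step 11 as a crude solution, as is general for 2,6-disubstituted benzonitrile oxides.

## Route

Step 1
Reactants: 1 syringaldehyde (4-hydroxy-3,5-dimethoxybenzaldehyde)
Product: 2 4-(benzyloxy)-3,5-dimethoxybenzaldehyde
Conditions: BnBr, K2CO3, DMF, rt
Reagents that add atoms: benzyl bromide, BrCc1ccccc1
Why: Williamson O-alkylation of the phenoxide; the benzyl ether marks the future C6 hydroxyl and should survive every step up to the final hydrogenolysis.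

Step 2
Reactants: 2 4-(benzyloxy)-3,5-dimethoxybenzaldehyde
Product: 3 4-(benzyloxy)-2-bromo-3,5-dimethoxybenzaldehyde
Conditions: NBS, MeCN, rt to 50 °C
Reagents that add atoms: N-bromosuccinimide, O=C1CCC(=O)N1Br
Why: Electrophilic aromatic bromination; the two free ring positions of 2 are equivalent by symmetry and each is activated by an ortho and a para alkoxy group, so monobromination can give only 3, and NBS avoids free HBr that could attack the benzyl ether.

Step 3
Reactants: 3 4-(benzyloxy)-2-bromo-3,5-dimethoxybenzaldehyde
Product: 4 4-(benzyloxy)-2,3,5-trimethoxybenzaldehyde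
Conditions: NaOMe, CuBr (cat.), MeOH/DMF, 90 °C
Reagents that add atoms: sodium methoxide, C[O-].[Na+]
Why: Copper-catalysed Ullmann-type methoxylation of an aryl bromide, assisted by the ortho formyl group; it installs the future C8 methoxy group and leaves the benzyl ether alone.

Step 4
Reactants: 4 4-(benzyloxy)-2,3,5-trimethoxybenzaldehyde
Product: 6 4-(benzyloxy)-2,3,5-trimethoxyphenol, via aryl formate 5 (not isolated)
Conditions: mCPBA, CH2Cl2, 0 °C to rt; wash (aq NaHCO3); then K2CO3 (cat.), MeOH, rt
Reagents that add atoms: mCPBA (3-chloroperoxybenzoic acid), OOC(=O)c1cccc(Cl)c1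
Why: Baeyer–Villiger (Dakin-type) oxidation in which the electron-rich aryl group migrates in preference to hydrogen, followed by methanolysis of the formate; keeping the phenol masked as 5 until the peracid is washed out limits over-oxidation to a quinone.

Step 5
Reactants: 6 4-(benzyloxy)-2,3,5-trimethoxyphenol
Product: 7 3-(benzyloxy)-6-hydroxy-2,4,5-trimethoxybenzaldehyde
Conditions: MgCl2, Et3N, (CH2O)n, MeCN, reflux
Reagents that add atoms: paraformaldehyde (as formaldehyde), C=O
Why: Magnesium-mediated ortho-formylation (Casnati–Skattebøl) through the phenoxymagnesium–formaldehyde chelate, a second formaldehyde acting as hydride acceptor; the only unsubstituted ring carbon is ortho to the hydroxyl, so there is no regiochemical choice.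

Step 6
Reactants: 7 3-(benzyloxy)-6-hydroxy-2,4,5-trimethoxybenzaldehyde
Product: 8 3-(benzyloxy)-2,4,5-trimethoxy-6-(methoxymethoxy)benzaldehyde
Conditions: MOMCl, i-Pr2NEt, CH2Cl2, 0 °C to rt
Reagents that add atoms: chloromethyl methyl ether (MOMCl), COCCl
Why: O-alkylation of the hydrogen-bonded salicylaldehyde phenol; the acetal is stable to the base, oxidant, heat and reductant of steps 7 to 12 and is the one group that the acid of step 13 removes.

Step 7
Reactants: 8 3-(benzyloxy)-2,4,5-trimethoxy-6-(methoxymethoxy)benzaldehyde
Product: 9 (E)-3-(benzyloxy)-2,4,5-trimethoxy-6-(methoxymethoxy)benzaldehyde oxime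
Conditions: NH2OH·HCl, NaOAc, EtOH/H2O, rt
Reagents that add atoms: hydroxylamine hydrochloride, NO.Cl
Why: Condensation of the aldehyde with hydroxylamine under buffered conditions that spare the MOM acetal; the (E)-aldoxime is the expected isomer and its geometry is erased in step 8.

Step 8
Reactants: 9 (E)-3-(benzyloxy)-2,4,5-trimethoxy-6-(methoxymethoxy)benzaldehyde oxime
Product: 11 3-(benzyloxy)-2,4,5-trimethoxy-6-(methoxymethoxy)benzonitrile oxide, via hydroximoyl chloride 10 (not isolated)
Conditions: NCS, DMF, rt; then Et3N, 0 °C; cold aqueous work-up
Reagents that add atoms: none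
Why: Chlorination of the aldoxime C–H with NCS and dehydrochlorination by Et3N, the standard generation of aryl nitrile oxides; ring A bears no hydrogen, so ring chlorination cannot compete, and the flanking OMe and OMOM groups retard dimerization to the furoxan.

Step 9
Reactants: 12 2-hydroxy-6-methoxybenzaldehyde
Product: 13 2-(benzyloxy)-6-methoxybenzaldehyde
Conditions: BnBr, K2CO3, DMF, 60 °C
Reagents that add atoms: benzyl bromide, BrCc1ccccc1
Why: Williamson benzylation of the chelated phenol; the benzyl group keeps the ring B oxygen from acting as a nucleophile in step 13.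

Step 10
Reactants: 13 2-(benzyloxy)-6-methoxybenzaldehyde
Product: 14 1-(benzyloxy)-2-ethynyl-3-methoxybenzene
Conditions: dimethyl (1-diazo-2-oxopropyl)phosphonate, K2CO3, MeOH, rt
Reagents that add atoms: dimethyl (1-diazo-2-oxopropyl)phosphonate (Ohira–Bestmann reagent), COP(=O)(OC)C(=[N+]=[N-])C(C)=O
Why: Seyferth–Gilbert homologation in the Ohira–Bestmann variant; methanolysis releases the diazomethylphosphonate anion, which adds to the aldehyde, and the derived alkylidene carbene rearranges by 1,2-hydrogen shift to the terminal alkyne under conditions that the benzyl ether tolerates.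

Step 11
Reactants: 11 3-(benzyloxy)-2,4,5-trimethoxy-6-(methoxymethoxy)benzonitrile oxide; 14 1-(benzyloxy)-2-ethynyl-3-methoxybenzene
Product: 15 3-[3-(benzyloxy)-2,4,5-trimethoxy-6-(methoxymethoxy)phenyl]-5-[2-(benzyloxy)-6-methoxyphenyl]isoxazole
Conditions: toluene, 70 °C (14 in slight excess)
Reagents that add atoms: none
Why: Thermal, concerted but asynchronous [3+2] cycloaddition (Huisgen) of the nitrile oxide dipole of 11 across the terminal triple bond of 14: the dipole carbon bonds to the terminal alkyne carbon (future C4–C3) and the dipole oxygen to the internal carbon (future O–C2). The closest known reaction type is the addition of persistent 2,6-disubstituted benzonitrile oxides to arylacetylenes, which gives 3,5-diarylisoxazoles. The one ring closed, the five-membered isoxazole, forms by intermolecular 4π + 2π union of a three-atom and a two-atom component, both ring bonds being made in the same step, and it is aromatic as formed. No stereocentre is created. The step needs 3,5- over 3,4-regioselectivity; this follows from the terminal alkyne, whose unhindered CH terminus takes the aryl-bearing dipole carbon while the aryl-substituted carbon takes oxygen, the usual electronic outcome for arylacetylenes, reinforced here by the ortho substituents on both partners. It also needs cycloaddition to outrun dimerization to the furoxan and rearrangement to the isocyanate; the OMe and OMOM groups flanking the CNO group suppress dimerization, and the temperature is kept below that at which hindered nitrile oxides isomerize. No base or nucleophile is present and neither partner has a free OH, so 1,3-addition to the dipole has no partner.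

Step 12
Reactants: 15 3-[3-(benzyloxy)-2,4,5-trimethoxy-6-(methoxymethoxy)phenyl]-5-[2-(benzyloxy)-6-methoxyphenyl]isoxazole
Product: 16 (Z)-3-amino-3-[3-(benzyloxy)-2,4,5-trimethoxy-6-(methoxymethoxy)phenyl]-1-[2-(benzyloxy)-6-methoxyphenyl]prop-2-en-1-one
Conditions: Mo(CO)6, MeCN/H2O, reflux
Reagents that add atoms: none
Why: Reductive cleavage of the isoxazole N–O bond by zerovalent molybdenum, with water supplying the two hydrogens; it should give the hydrogen-bonded (Z)-β-enaminone with nitrogen on C4 and the ketone on C2, and unlike catalytic hydrogenation it leaves the benzyl ethers in place.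

Step 13
Reactants: 16 (Z)-3-amino-3-[3-(benzyloxy)-2,4,5-trimethoxy-6-(methoxymethoxy)phenyl]-1-[2-(benzyloxy)-6-methoxyphenyl]prop-2-en-1-one
Product: 17 6-(benzyloxy)-2-[2-(benzyloxy)-6-methoxyphenyl]-5,7,8-trimethoxy-4H-chromen-4-one
Conditions: 3 M aq HCl, MeOH, 65 °C
Reagents that add atoms: water, O
Why: Acid removes the MOM acetal, the freed C8a hydroxyl adds 6-exo-trig to the C2 carbonyl, and dehydration with hydrolysis of the C4 iminium gives the pyranone, as in the acid cyclodehydration of o-hydroxyaryl 1,3-diketones; only the ring A oxygen is free, so closure can run in one direction only.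

Step 14
Reactants: 17 6-(benzyloxy)-2-[2-(benzyloxy)-6-methoxyphenyl]-5,7,8-trimethoxy-4H-chromen-4-one
Product: 18 6,2'-dihydroxy-5,7,8,6'-tetramethoxyflavone
Conditions: H2 (1 atm), Pd/C, EtOAc/MeOH, rt
Reagents that add atoms: none
Why: Catalytic hydrogenolysis of both aryl benzyl ethers under neutral conditions, which spare the peri 5-methoxy group that Lewis acids would cleave; hydrogen uptake is followed so that the reaction is stopped before the C2=C3 bond is reduced.

## Compound list

1 | syringaldehyde (4-hydroxy-3,5-dimethoxybenzaldehyde) | COc1cc(C=O)cc(OC)c1O | starting material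
2 | 4-(benzyloxy)-3,5-dimethoxybenzaldehyde | COc1cc(C=O)cc(OC)c1OCc1ccccc1 | intermediate
3 | 4-(benzyloxy)-2-bromo-3,5-dimethoxybenzaldehyde | COc1cc(C=O)c(Br)c(OC)c1OCc1ccccc1 | intermediate
4 | 4-(benzyloxy)-2,3,5-trimethoxybenzaldehyde | COc1cc(C=O)c(OC)c(OC)c1OCc1ccccc1 | intermediate
5 | 4-(benzyloxy)-2,3,5-trimethoxyphenyl formate | COc1cc(OC=O)c(OC)c(OC)c1OCc1ccccc1 | intermediate
6 | 4-(benzyloxy)-2,3,5-trimethoxyphenol | COc1cc(O)c(OC)c(OC)c1OCc1ccccc1 | intermediate
7 | 3-(benzyloxy)-6-hydroxy-2,4,5-trimethoxybenzaldehyde | COc1c(C=O)c(O)c(OC)c(OC)c1OCc1ccccc1 | intermediate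
8 | 3-(benzyloxy)-2,4,5-trimethoxy-6-(methoxymethoxy)benzaldehyde | COCOc1c(OC)c(OC)c(OCc2ccccc2)c(OC)c1C=O | intermediate
9 | (E)-3-(benzyloxy)-2,4,5-trimethoxy-6-(methoxymethoxy)benzaldehyde oxime | COCOc1c(OC)c(OC)c(OCc2ccccc2)c(OC)c1/C=N/O | intermediate
10 | (Z)-3-(benzyloxy)-N-hydroxy-2,4,5-trimethoxy-6-(methoxymethoxy)benzenecarboximidoyl chloride | COCOc1c(OC)c(OC)c(OCc2ccccc2)c(OC)c1/C(Cl)=N/O | intermediate
11 | 3-(benzyloxy)-2,4,5-trimethoxy-6-(methoxymethoxy)benzonitrile oxide | COCOc1c(OC)c(OC)c(OCc2ccccc2)c(OC)c1C#[N+][O-] | intermediate
12 | 2-hydroxy-6-methoxybenzaldehyde | COc1cccc(O)c1C=O | starting material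
13 | 2-(benzyloxy)-6-methoxybenzaldehyde | COc1cccc(OCc2ccccc2)c1C=O | intermediate
14 | 1-(benzyloxy)-2-ethynyl-3-methoxybenzene | COc1cccc(OCc2ccccc2)c1C#C | intermediate
15 | 3-[3-(benzyloxy)-2,4,5-trimethoxy-6-(methoxymethoxy)phenyl]-5-[2-(benzyloxy)-6-methoxyphenyl]isoxazole | COCOc1c(OC)c(OC)c(OCc2ccccc2)c(OC)c1-c1cc(-c2c(OC)cccc2OCc2ccccc2)on1 | intermediate
16 | (Z)-3-amino-3-[3-(benzyloxy)-2,4,5-trimethoxy-6-(methoxymethoxy)phenyl]-1-[2-(benzyloxy)-6-methoxyphenyl]prop-2-en-1-one | N/C(=C\C(=O)c1c(OC)cccc1OCc1ccccc1)c1c(OC)c(OCc2ccccc2)c(OC)c(OC)c1OCOC | intermediate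
17 | 6-(benzyloxy)-2-[2-(benzyloxy)-6-methoxyphenyl]-5,7,8-trimethoxy-4H-chromen-4-one | COc1cccc(OCc2ccccc2)c1-c1cc(=O)c2c(OC)c(OCc3ccccc3)c(OC)c(OC)c2o1 | intermediate
18 | 6,2'-dihydroxy-5,7,8,6'-tetramethoxyflavone | COc1cccc(O)c1-c1cc(=O)c2c(OC)c(O)c(OC)c(OC)c2o1 | target

## Step count and least certain steps

Total: 14 steps. Longest linear sequence: 12 steps (steps 1 to 8 and 11 to 14, from 1). The ring B branch is steps 9 and 10.

**Step 11 (key step).** Both partners are di-ortho-substituted, so the cycloaddition may be slow enough for thermal isomerization of the nitrile oxide to the isocyanate, or slow dimerization, to take over. Loss of 3,5-regiocontrol is the lesser concern. The fallback forms C4–C3 by carbonyl addition instead; it sets out from 8 and 14 and returns to the route at 17. Alkyne 14 would be deprotonated (n-BuLi, THF, −78 °C) and added to aldehyde 8 to give 1-[3-(benzyloxy)-2,4,5-trimethoxy-6-(methoxymethoxy)phenyl]-3-[2-(benzyloxy)-6-methoxyphenyl]prop-2-yn-1-ol F1. MnO2 in CH2Cl2 should oxidize this to 1-[3-(benzyloxy)-2,4,5-trimethoxy-6-(methoxymethoxy)phenyl]-3-[2-(benzyloxy)-6-methoxyphenyl]prop-2-yn-1-one F2. HCl in MeOH would then remove the MOM group to give 1-[3-(benzyloxy)-6-hydroxy-2,4,5-trimethoxyphenyl]-3-[2-(benzyloxy)-6-methoxyphenyl]prop-2-yn-1-one F3, and Et2NH in EtOH should close the pyranone 6-endo by conjugate addition–elimination to give 17.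

**Step 3.** Methoxide may attack the free aldehyde (hydride-transfer redox chemistry), or the bromide may be reduced off instead of substituted, at a crowded and electron-rich position. The fallback forms the C–O bond by oxidation of a carbon–boron bond; it sets out from 3 and returns at 4. Aldehyde 3 would be converted with HC(OMe)3 and catalytic TsOH in MeOH into 2-(benzyloxy)-4-bromo-5-(dimethoxymethyl)-1,3-dimethoxybenzene F4. Bromine–lithium exchange (n-BuLi, THF, −78 °C), borylation with B(OMe)3 and oxidative work-up (H2O2, NaOH) should give 3-(benzyloxy)-6-(dimethoxymethyl)-2,4-dimethoxyphenol F5. Methylation (MeI, K2CO3, acetone) would give 2-(benzyloxy)-5-(dimethoxymethyl)-1,3,4-trimethoxybenzene F6, and dilute aqueous HCl in THF would release the aldehyde to give 4.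

**Step 5.** Formylation may stall because the magnesium phenoxide is chelated by the neighbouring methoxy group and the reacting carbon is crowded, and long heating favours methoxymethylation or diarylmethane formation. The fallback reverses the order of protection and formylation and uses directed ortho-metalation; it sets out from 6 and returns at 8, bypassing 7. Phenol 6 would be protected (MOMCl, i-Pr2NEt) as 2-(benzyloxy)-1,3,4-trimethoxy-5-(methoxymethoxy)benzene F7. The single ring hydrogen of this ether lies between OMOM and OMe and should be removed by n-BuLi/TMEDA in THF (−78 to 0 °C); quenching with DMF would give 8 directly.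

**Step 13.** The cascade may stop short: the hindered vinylogous amide may resist hydrolysis, or the C4 nitrogen may be retained after ring closure, and prolonged heating in acid to force it risks loss of a benzyl group. The fallback separates hydrolysis from dehydration; it sets out from 16 and returns at 17. Aqueous HCl (1 M) in THF at room temperature to 40 °C should hydrolyse the enaminone and the MOM acetal to 1-[3-(benzyloxy)-6-hydroxy-2,4,5-trimethoxyphenyl]-3-[2-(benzyloxy)-6-methoxyphenyl]propane-1,3-dione F8. This diketone would then be cyclodehydrated under anhydrous conditions (catalytic TsOH, toluene, 80 °C), the classical end of a Baker–Venkataraman sequence, to give 17.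

**Step 10.** Addition of the diazophosphonate anion to the hindered, electron-rich aldehyde may be slow, so that the reagent decomposes first. The fallback is the two-stage Corey–Fuchs route; it sets out from 13 and returns at 14. CBr4 and PPh3 in CH2Cl2 would convert 13 into 1-(benzyloxy)-2-(2,2-dibromoethenyl)-3-methoxybenzene F9, and n-BuLi (2 equiv, THF, −78 °C) followed by water should give 14 by elimination, bromine–lithium exchange and 1,2-shift.

## Further compounds

F1 | step 11 | 1-[3-(benzyloxy)-2,4,5-trimethoxy-6-(methoxymethoxy)phenyl]-3-[2-(benzyloxy)-6-methoxyphenyl]prop-2-yn-1-ol (racemic) | COCOc1c(OC)c(OC)c(OCc2ccccc2)c(OC)c1C(O)C#Cc1c(OC)cccc1OCc1ccccc1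
F2 | step 11 | 1-[3-(benzyloxy)-2,4,5-trimethoxy-6-(methoxymethoxy)phenyl]-3-[2-(benzyloxy)-6-methoxyphenyl]prop-2-yn-1-one | COCOc1c(OC)c(OC)c(OCc2ccccc2)c(OC)c1C(=O)C#Cc1c(OC)cccc1OCc1ccccc1
F3 | step 11 | 1-[3-(benzyloxy)-6-hydroxy-2,4,5-trimethoxyphenyl]-3-[2-(benzyloxy)-6-methoxyphenyl]prop-2-yn-1-one | COc1c(O)c(C(=O)C#Cc2c(OC)cccc2OCc2ccccc2)c(OC)c(OCc2ccccc2)c1OC
F4 | step 3 | 2-(benzyloxy)-4-bromo-5-(dimethoxymethyl)-1,3-dimethoxybenzene | COc1cc(C(OC)OC)c(Br)c(OC)c1OCc1ccccc1
F5 | step 3 | 3-(benzyloxy)-6-(dimethoxymethyl)-2,4-dimethoxyphenol | COc1cc(C(OC)OC)c(O)c(OC)c1OCc1ccccc1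
F6 | step 3 | 2-(benzyloxy)-5-(dimethoxymethyl)-1,3,4-trimethoxybenzene | COc1cc(C(OC)OC)c(OC)c(OC)c1OCc1ccccc1
F7 | step 5 | 2-(benzyloxy)-1,3,4-trimethoxy-5-(methoxymethoxy)benzene | COCOc1cc(OC)c(OCc2ccccc2)c(OC)c1OC
F8 | step 13 | 1-[3-(benzyloxy)-6-hydroxy-2,4,5-trimethoxyphenyl]-3-[2-(benzyloxy)-6-methoxyphenyl]propane-1,3-dione | Oc1c(OC)c(OC)c(OCc2ccccc2)c(OC)c1C(=O)CC(=O)c1c(OC)cccc1OCc1ccccc1
F9 | step 10 | 1-(benzyloxy)-2-(2,2-dibromoethenyl)-3-methoxybenzene | COc1cccc(OCc2ccccc2)c1C=C(Br)Br
A1 | alternative 1 | 4-[(tert-butyldimethylsilyl)oxy]-2,3,5-trimethoxyphenol | COc1cc(O)c(OC)c(OC)c1O[Si](C)(C)C(C)(C)C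
A2 | alternative 1 | 4-[(tert-butyldimethylsilyl)oxy]-2,3-dimethoxy-4-(1-methoxyethenyl)cyclobut-2-en-1-one (racemic) | COC(=C)C1(O[Si](C)(C)C(C)(C)C)C(OC)=C(OC)C1=O
A3 | alternative 1 | dimethyl squarate (3,4-dimethoxycyclobut-3-ene-1,2-dione) | COC1=C(OC)C(=O)C1=O
A4 | alternative 2 | 6-(benzyloxy)-2-(2-hydroxy-6-methoxyphenyl)-5,7,8-trimethoxy-4H-chromen-4-one | COc1cccc(O)c1-c1cc(=O)c2c(OC)c(OCc3ccccc3)c(OC)c(OC)c2o1
A5 | alternative 2 | 6-(benzyloxy)-5,7,8-trimethoxy-2-(methoxyethynyl)-4H-chromen-4-one | COC#Cc1cc(=O)c2c(OC)c(OCc3ccccc3)c(OC)c(OC)c2o1
A6 | alternative 2 | cyclobut-2-en-1-one | O=C1CC=C1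
A7 | alternative 3 | 6-(benzyloxy)-2-[2-(benzyloxy)-6-methoxyphenyl]-5,7,8-trimethoxy-4H-chromen-4-one | COc1cccc(OCc2ccccc2)c1-c1cc(=O)c2c(OC)c(OCc3ccccc3)c(OC)c(OC)c2o1
A8 | alternative 3 | 4-(benzyloxy)-2-iodo-3,5,6-trimethoxyphenol | COc1c(O)c(I)c(OC)c(OCc2ccccc2)c1OC
A9 | alternative 3 | carbon monoxide | [C-]#[O+]
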